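**Strategy**

The cyclohexane core is cut across C2–C3 and C5–C6 (ring numbered C1 = side-chain carbon, C2 = CH2, C3–C5 = O–C–C(Me)(OH)–C–O, C6 = CHOH). C3–C4–C5 is a latent dihydroxyacetone and C2–C1–C6 a latent 2-substituted acrolein. One amino-acid-catalysed domino Michael/aldol [3+3] annulation of bis-silylated dihydroxyacetone with an acrolein that carries a masked acetyl group forms both bonds and sets C1, C3, C5 and C6, C1 by dynamic resolution. Methyl addition to the C4 ketone, side-chain growth from the acetyl group, triple angeloylation and a late epoxidation finish the target.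

Key step: step 3

Remark on numbering: locants C1–C6 (ring) and C1′–C5′ (side chain: C1′ = C(=CH2), C2′ = CH–O, C3′ = CH2, C4′ = epoxide CH, C5′ = CMe2) in the text are those of the target; systematic names in the compound list use their own locants.

Remark on the chemistry: the enantiomer of the threonine catalyst (step 3) and of the sulfonamide ligand (step 8) are those predicted by the stated models; the mirror-image catalyst or ligand would be taken if a model run showed the opposite sense.

Compounds 1, 4 and 11 are assumed to be purchased.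

**Route**

Step 1
Reactants: 1 ethyl (2-methyl-1,3-dioxolan-2-yl)acetate
Product: 2 (2-methyl-1,3-dioxolan-2-yl)acetaldehyde
Conditions: iBu2AlH (1.05 equiv), CH2Cl2, −78 °C; MeOH, aq. potassium sodium tartrate
Reagents that add atoms: none
Why: Half-reduction of an ester with an aluminium hydride, whose tetrahedral aluminium alkoxide is stable at −78 °C and collapses to the aldehyde only on work-up; no stereocentre.

Step 2
Reactants: 2 (2-methyl-1,3-dioxolan-2-yl)acetaldehyde
Product: 3 2-(2-methyl-1,3-dioxolan-2-yl)prop-2-enal
Conditions: 37% aq. formaldehyde, pyrrolidine (10 mol%), propionic acid (10 mol%), iPrOH, 45 °C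
Reagents that add atoms: formaldehyde, C=O
Why: Organocatalytic α-methylenation (Mannich condensation through the enamine, then amine elimination) at the only enolisable position; no stereocentre.

Step 3
Reactants: 3 2-(2-methyl-1,3-dioxolan-2-yl)prop-2-enal; 4 1,3-bis(tert-butyldimethylsilyloxy)propan-2-one
Product: 6 (2S,3S,4S,6S)-2,6-bis(tert-butyldimethylsilyloxy)-3-hydroxy-4-(2-methyl-1,3-dioxolan-2-yl)cyclohexan-1-one, via keto aldehyde 5 (not isolated)
Conditions: 4 (2 equiv), O-tert-butyl-D-threonine (20 mol%), N-methylpyrrolidone/H2O (97:3), 4 °C to rt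
Reagents that add atoms: none
Why: The threonine amine condenses with 4 to a Z-enamine (N–H···O–Si hydrogen bond) that adds to the CH2 terminus of 3 (C2–C3 bond); the iminium formed tautomerises to the enamine on the other α-carbon, which closes on the aldehyde (C5–C6 bond), and hydrolysis returns the catalyst. This is the Stork α,α′-annulation of a ketone enamine with an acrolein (domino Michael/aldol, formal [3+3]), run with the primary-amino-acid catalysis known for aldol reactions of silylated dihydroxyacetone. The single ring closes by a 6-(enolendo)-exo-trig aldol through a chair. C3 and C5 are set by the catalyst, which shields the same enamine face in both events and so gives the trans (S,S) pair, C5–OTBS equatorial from the Z-enamine and C3–OTBS axial by allylic 1,3-strain; C6–OH comes out axial, cis to O5, because the aldehyde oxygen is hydrogen-bonded to the carboxylic acid beside nitrogen; C1 is set dynamically, since 5 epimerises at C1 (α to CHO) and only the epimer with the bulky dioxolanyl group equatorial cyclises. The step needs a single Michael/aldol pairing, which the substrates secure: 3 has no α-hydrogen and cannot act as donor, 4 is symmetric, and every other aldol closure of 5 would give a four-membered ring.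

Step 4
Reactants: 6 (2S,3S,4S,6S)-2,6-bis(tert-butyldimethylsilyloxy)-3-hydroxy-4-(2-methyl-1,3-dioxolan-2-yl)cyclohexan-1-one
Product: 7 (1R,2S,3S,4S,6S)-2,6-bis(tert-butyldimethylsilyloxy)-1-methyl-4-(2-methyl-1,3-dioxolan-2-yl)cyclohexane-1,3-diol
Conditions: MeMgBr (4 equiv), THF/CH2Cl2, −78 to −30 °C; aq. NH4Cl
Reagents that add atoms: methylmagnesium bromide, C[Mg]Br
Why: Grignard 1,2-addition in which the first equivalent turns the axial C6–OH into a magnesium alkoxide that chelates the ketone and blocks the syn-axial face, so methyl should enter along the equatorial trajectory of the chair locked by the equatorial dioxolanyl group, making the new C4–OH axial, cis to O5 and O6 and trans to O3.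

Step 5
Reactants: 7 (1R,2S,3S,4S,6S)-2,6-bis(tert-butyldimethylsilyloxy)-1-methyl-4-(2-methyl-1,3-dioxolan-2-yl)cyclohexane-1,3-diol
Product: 9 methyl ketone (C4/C6 acetonide, C1 acetyl), via acetonide ketal 8 (not isolated)
Conditions: 2-methoxypropene (2 equiv), PPTS (10 mol%), dry acetone, 0 °C; then 45 °C
Reagents that add atoms: 2-methoxypropene, COC(C)=C
Why: Acid-catalysed acetalisation of the cis-diaxial C4/C6 diol, then transketalisation of the dioxolane to the solvent acetone, which frees the methyl ketone while the diol acetonide persists because its exchange with acetone is degenerate; no stereocentre is touched.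

Step 6
Reactants: 9 methyl ketone (C4/C6 acetonide, C1 acetyl)
Product: 10 alkenyl triflate (C1 bears C(OTf)=CH2)
Conditions: KN(SiMe3)2 (1.2 equiv), THF, −78 °C; PhNTf2, −78 to 0 °C
Reagents that add atoms: N-phenylbis(trifluoromethanesulfonimide), O=S(=O)(N(c1ccccc1)S(=O)(=O)C(F)(F)F)C(F)(F)F
Why: Kinetic enolate formation at the unhindered methyl group followed by O-sulfonylation (enol triflate synthesis); the C1–H is not removed at −78 °C, so C1 keeps its configuration.

Step 7
Reactants: 11 4-methylpent-3-en-1-ol
Product: 12 4-methylpent-3-enal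
Conditions: Dess–Martin periodinane, NaHCO3, CH2Cl2, 0 °C; used at once
Reagents that add atoms: none
Why: Dess–Martin oxidation of a primary alcohol under buffered conditions that should not move the β,γ-double bond into conjugation; no stereocentre.

Step 8
Reactants: 10 alkenyl triflate (C1 bears C(OTf)=CH2); 12 4-methylpent-3-enal
Product: 13 (S)-allylic alcohol (C1 bears C(=CH2)–CH(OH)–CH2–CH=CMe2)
Conditions: CrCl2 (4 equiv), NiCl2 (2 mol%), (R)-N-[2-(4-isopropyl-4,5-dihydro-1,3-oxazol-2-yl)-6-methylphenyl]methanesulfonamide (4.4 equiv), Et3N, THF, rt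
Reagents that add atoms: none
Why: Nozaki–Hiyama–Kishi coupling, in which zerovalent nickel inserts into the C–OTf bond, the alkenyl group passes to chromium and the trivalent alkenylchromium adds to the aldehyde; the chiral oxazoline–sulfonamide ligand on chromium is expected to direct Re-face addition and so set C2′ as S under reagent control.

Step 9
Reactants: 13 (S)-allylic alcohol
Product: 14 triol (free OH at C3, C5 and C2′; C4/C6 acetonide)
Conditions: Bu4NF (5 equiv), THF, rt to 45 °C
Reagents that add atoms: none
Why: Fluoride-induced cleavage of both silyl ethers (desilylation), to which the acetonide, the alkenes and the allylic alcohol are inert.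

Step 10
Reactants: 14 triol
Product: 15 tris-angelate (C4/C6 acetonide)
Conditions: angelic acid (6 equiv), 2,4,6-trichlorobenzoyl chloride (6 equiv), Et3N, toluene, rt; then 14, 80 °C, no DMAP
Reagents that add atoms: angelic acid, C/C=C(/C)C(=O)O
Why: Yamaguchi-type esterification through the preformed mixed anhydride acylates the three secondary hydroxyls with retention; leaving out DMAP avoids the addition/elimination path that turns angelates into tiglates, and the acetonide keeps O4 and O6 out of the reaction.

Step 11
Reactants: 15 tris-angelate (C4/C6 acetonide)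
Product: 16 diol tris-angelate (de-epoxy target)
Conditions: AcOH/THF/H2O (3:1:1), 40 °C
Reagents that add atoms: none
Why: Mild acetal hydrolysis of the strained bridged acetonide; the esters and both alkenes should tolerate aqueous acetic acid, and the trans-diaxial O3 ester cannot migrate to O4.

Step 12
Reactants: 16 diol tris-angelate
Product: 17 target
Conditions: L-fructose-derived ketone catalyst of the Shi epoxidation (30 mol%), KHSO5 (Oxone), K2CO3, Bu4NHSO4, MeCN/dimethoxymethane, aq. Na2B4O7 buffer, 0 °C
Reagents that add atoms: potassium peroxymonosulfate (Oxone), [K+].[O-]S(=O)(=O)OO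
Why: Shi asymmetric epoxidation, in which the chiral dioxirane attacks the most electron-rich trisubstituted alkene (the 1,1-disubstituted alkene and the angelates react more slowly) through the spiro transition state; the L-fructose-derived ketone should give the (S)-epoxide at C4′, the mirror image of the (R)-epoxide expected from the D-fructose-derived catalyst.

**Compound list**

1 | ethyl (2-methyl-1,3-dioxolan-2-yl)acetate | CCOC(=O)CC1(C)OCCO1 | starting material
2 | (2-methyl-1,3-dioxolan-2-yl)acetaldehyde | O=CCC1(C)OCCO1 | intermediate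
3 | 2-(2-methyl-1,3-dioxolan-2-yl)prop-2-enal | C=C(C=O)C1(C)OCCO1 | intermediate
4 | 1,3-bis(tert-butyldimethylsilyloxy)propan-2-one | CC(C)(C)[Si](C)(C)OCC(=O)CO[Si](C)(C)C(C)(C)C | starting material
5 | (4S)-4,6-bis(tert-butyldimethylsilyloxy)-2-(2-methyl-1,3-dioxolan-2-yl)-5-oxohexanal, C2 epimers in equilibrium (not isolated) | CC(C)(C)[Si](C)(C)OCC(=O)[C@@H](O[Si](C)(C)C(C)(C)C)CC(C=O)C1(C)OCCO1 | intermediate
6 | (2S,3S,4S,6S)-2,6-bis(tert-butyldimethylsilyloxy)-3-hydroxy-4-(2-methyl-1,3-dioxolan-2-yl)cyclohexan-1-one | CC1(OCCO1)[C@H]2C[C@H](O[Si](C)(C)C(C)(C)C)C(=O)[C@@H](O[Si](C)(C)C(C)(C)C)[C@H]2O | intermediate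
7 | (1R,2S,3S,4S,6S)-2,6-bis(tert-butyldimethylsilyloxy)-1-methyl-4-(2-methyl-1,3-dioxolan-2-yl)cyclohexane-1,3-diol | CC1(OCCO1)[C@H]2C[C@H](O[Si](C)(C)C(C)(C)C)[C@@](C)(O)[C@@H](O[Si](C)(C)C(C)(C)C)[C@H]2O | intermediate
8 | acetonide of 7: isopropylidene acetal bridging the two hydroxyl oxygens (2,4-dioxabicyclo[3.3.1]nonane), dioxolane intact, ring configuration as in 7 (not isolated) | CC1(OCCO1)[C@H]2C[C@H](O[Si](C)(C)C(C)(C)C)[C@@](C)(O3)[C@@H](O[Si](C)(C)C(C)(C)C)[C@H]2OC3(C)C | intermediate
9 | methyl ketone: as 8, with the 2-methyl-1,3-dioxolan-2-yl group replaced by acetyl | CC(=O)[C@H]2C[C@H](O[Si](C)(C)C(C)(C)C)[C@@](C)(O3)[C@@H](O[Si](C)(C)C(C)(C)C)[C@H]2OC3(C)C | intermediate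
10 | alkenyl triflate: as 9, with acetyl replaced by 1-(trifluoromethanesulfonyloxy)ethenyl | C=C(OS(=O)(=O)C(F)(F)F)[C@H]2C[C@H](O[Si](C)(C)C(C)(C)C)[C@@](C)(O3)[C@@H](O[Si](C)(C)C(C)(C)C)[C@H]2OC3(C)C | intermediate
11 | 4-methylpent-3-en-1-ol | CC(C)=CCCO | starting material
12 | 4-methylpent-3-enal | CC(C)=CCC=O | intermediate
13 | (S)-allylic alcohol: as 10, with the triflate replaced by (1S)-1-hydroxy-4-methylpent-3-en-1-yl, giving ring–C(=CH2)–CH(OH)–CH2–CH=CMe2 | C=C([C@H](CC=C(C)C)O)[C@H]2C[C@H](O[Si](C)(C)C(C)(C)C)[C@@](C)(O3)[C@@H](O[Si](C)(C)C(C)(C)C)[C@H]2OC3(C)C | intermediate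
14 | triol: 13 without the two silyl groups (free OH at C3, C5, C2′) | C=C([C@H](CC=C(C)C)O)[C@H]2C[C@H](O)[C@@](C)(O3)[C@@H](O)[C@H]2OC3(C)C | intermediate
15 | tris-angelate: 14 with O3, O5 and O2′ esterified as (Z)-2-methylbut-2-enoates, acetonide retained | C=C([C@H](CC=C(C)C)OC(=O)/C(C)=C\C)[C@H]2C[C@H](OC(=O)/C(C)=C\C)[C@@](C)(O3)[C@@H](OC(=O)/C(C)=C\C)[C@H]2OC3(C)C | intermediate
16 | diol tris-angelate: 15 without the acetonide (free OH at C4 and C6; side-chain C4′=C5′ alkene) | C=C([C@H](CC=C(C)C)OC(=O)/C(C)=C\C)[C@H]1C[C@H](OC(=O)/C(C)=C\C)[C@@](C)(O)[C@@H](OC(=O)/C(C)=C\C)[C@H]1O | intermediate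
17 | target: ring C1 (R), C3 (S), C4 (R), C5 (S), C6 (S); side chain C2′ (S), epoxide C4′ (S); angelates at O3, O5, O2′; free OH at C4 and C6 | C=C([C@H](C[C@@H]1OC1(C)C)OC(=O)/C(C)=C\C)[C@H]1C[C@H](OC(=O)/C(C)=C\C)[C@@](C)(O)[C@@H](OC(=O)/C(C)=C\C)[C@H]1O | target

**Step count**

Total: 12 steps. Longest linear sequence: 11 steps (steps 1–6 and 8–12, from 1 to 17).

**Three steps most likely to fail**

1. Step 3 (annulation). The amino-acid catalyst may be tied up as an unreactive imine of the enal, the hindered enamine may add too slowly, and the aldol may close with the wrong hydroxyl orientation or lose the C3 configuration by re-enolisation. The fallback sets out from 4 (with 3) and comes back at 6, separating the two bond formations. Ketone 4 is converted with Me3SiOTf/Et3N into the silyl enol ether (Z)-1,3-bis(tert-butyldimethylsilyloxy)-2-(trimethylsilyloxy)prop-1-ene F1. Mukaiyama–Michael addition of F1 to 3 under Yb(OTf)3 catalysis (CH2Cl2, −40 °C) and aqueous work-up should give keto aldehyde 5, now isolated as an epimer mixture. Compound 5 is then cyclised on its own with O-tert-butyl-D-threonine, where C1 and C3 still equilibrate through the enamines, to give 6.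

2. Step 4 (methyl addition). The equatorial and axial trajectories may compete, because the axial C3 silyl ether favours the other face on stereoelectronic grounds; enolisation or retro-aldol cleavage of the magnesium aldolate may also intervene. The fallback sets out from 6 and comes back at 7, moving the stereocontrol from carbonyl addition to a hydroxyl-directed epoxidation. Petasis methylenation of 6 with Cp2TiMe2 (toluene, 65 °C) should give the exocyclic alkene F2. Epoxidation with VO(acac)2/tBuOOH, directed by the homoallylic axial C6–OH, should give the spiro-epoxide F3 with the oxirane oxygen cis to that hydroxyl. Hydride opening at the CH2 terminus with LiEt3BH (THF, 0 °C) then gives 7.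

3. Step 10 (triple angeloylation). Acylation of the hindered C5 hydroxyl may stay incomplete, and the Z-configured acyl group may isomerise to the E (tigloyl) form under forcing conditions. The fallback sets out from 14 and comes back at 15, building the Z-alkenes after the ester bonds. Triol 14 is acylated with 2-[bis(2,2,2-trifluoroethoxy)phosphoryl]propanoic acid (N-ethyl-N′-(3-dimethylaminopropyl)carbodiimide hydrochloride, DMAP, CH2Cl2) to the tris(phosphonopropionate) F4. A threefold Still–Gennari olefination of F4 with acetaldehyde (KN(SiMe3)2, 18-crown-6, THF, −78 °C) should then give the three (Z)-2-methylbut-2-enoates of 15.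

Further compounds
F1 | step 3 | (Z)-1,3-bis(tert-butyldimethylsilyloxy)-2-(trimethylsilyloxy)prop-1-ene | C[Si](C)(C)O/C(CO[Si](C)(C)C(C)(C)C)=C\O[Si](C)(C)C(C)(C)C
F2 | step 4 | exocyclic alkene: 6 with the ketone C=O replaced by C=CH2, ring configuration as in 6 | CC1(OCCO1)[C@H]2C[C@H](O[Si](C)(C)C(C)(C)C)C(=C)[C@@H](O[Si](C)(C)C(C)(C)C)[C@H]2O
F3 | step 4 | spiro-epoxide of F2, oxirane oxygen cis to the C6 hydroxyl | CC1(OCCO1)[C@H]2C[C@H](O[Si](C)(C)C(C)(C)C)[C@]3(CO3)[C@@H](O[Si](C)(C)C(C)(C)C)[C@H]2O
F4 | step 10 | tris(phosphonopropionate): 14 with O3, O5 and O2′ esterified by 2-[bis(2,2,2-trifluoroethoxy)phosphoryl]propanoic acid (phosphonate α-carbons as epimer mixtures) | C=C([C@H](CC=C(C)C)OC(=O)C(C)P(=O)(OCC(F)(F)F)OCC(F)(F)F)[C@H]2C[C@H](OC(=O)C(C)P(=O)(OCC(F)(F)F)OCC(F)(F)F)[C@@](C)(O3)[C@@H](OC(=O)C(C)P(=O)(OCC(F)(F)F)OCC(F)(F)F)[C@H]2OC3(C)C
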